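Read the rate and leave the concentrations aside.

common to all: starting material 0.27 M; free catalyst 2.7 mM

| run | second substrate | reagent | remark |
|---|---|---|---|
| birch | 0.38 M | 0.27 M | run made earlier |
| oak | 0.59 M | 0.27 M | run made earlier |
| flask | 0.270 M | 0.270 M |  |

| run | time / h | target / % |
|---|---|---|
| birch | 0.250 | 2.6 |
| birch | 0.667 | 6.5 |
| birch | 1.33 | 11.5 |
| birch | 2.00 | 14.1 |
| birch | 3.00 | 18.8 |
| birch | 4.00 | 21.6 |
| birch | 5.00 | 23.7 |
| oak | 0.667 | 4.9 |
| oak | 1.33 | 8.4 |
| oak | 2.00 | 11.9 |
| oak | 3.00 | 14.4 |
| oak | 4.00 | 18.1 |
| oak | 5.00 | 19.1 |

(each reading ± 0.5 percentage points)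

- no earlier run changes the charge of free catalyst; that part of a forecast is a guess

- apparent order in free catalyst when 30% of the starting material are converted (percent change of the rate of making target for one percent more free catalyst charged)

Birch, from the charge to 0.667 h, opens at 0.0975 /h as a fraction of the charge. Oak, with 1.55 times the second substrate, opens at 0.0735 /h, slower than birch, so its opening rate is 0.754 of birch's.

Then each run slows. Between 2.00 h and 4.00 h birch makes 0.0375 /h. Call the rate kept that mean rate over the stretch divided by the opening rate: 0.385 in birch. Oak makes 0.0310 /h over the same stretch, a rate kept of 0.422, though these are readings with a scatter of 0.5 percentage points. Yet oak stands lower at 4.00 h, at 18.1% against 21.6%, so the slowing may go partly with the clock.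

Now reason on that, as my own reckoning. If the slowing went with conversion, you would get order 1. If it went with the clock, more free catalyst would reach 30% earlier with less slowing gathered, and the order would stand above 1. I put it at 1 or a little over, without a figure, since no run changed the free catalyst.

The forecast commits to 1.2: “a little above 1, skewed high”.

The flask gives 1.2, the forecast's value, with these steps behind it:

    starting material + free catalyst ⇌ catalyst intermediate A (K = 7.94 /M, k = 3.19 /M/min)
    reagent + catalyst intermediate A ⇌ free catalyst + target (K = 1.00, k = 2.13 /M/min)
    second substrate + free catalyst ⇌ catalyst intermediate B (K = 140 /M, k = 1.70 /M/min)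
    reagent + catalyst intermediate B → free catalyst + second product (k = 1.99 /M/min)

The number doesn't show where the catalyst stands: at 4.00 h the flask holds 34.5% as catalyst intermediate A, 36.4% as catalyst intermediate B and 29.1% free. A run at another charge of free catalyst showing plain proportion, order 1, would make the forecast wrong. The flask opens at 0.105 /h up to 0.400 h, and between 2.00 h and 4.00 h its rate kept is 0.407.

The data are simulated for substances that don't exist, noise included.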